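## Retrosynthetic overview

1. The C9 prenyl group is disconnected last: Tsuji–Trost C-prenylation of a tricyclic β-triketone, with the electrophile entering syn to the one-carbon C11 carbonyl bridge.
2. The tricycle is opened to a monocyclic dearomatised acylphloroglucinol carrying C(Me)(prenyl), a but-2-ynyl group and the isobutyryl group. One anodic radical–polar crossover cascade forms C1–C5 (5-exo-trig) and then C3–C4 (cation–alkyne 5-exo-dig), and turns the alkyne into the acetyl group.
3. Ring order: the six-membered trione ring is bought as the arene, then the bridged cyclopentanone ring (bicyclo[3.2.1] core) is closed, then the fused cyclopentane.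
4. The monocycle comes from 2-methylphloroglucinol by Friedel–Crafts acylation, C-butynylation and dearomative C-prenylation. Its only stereocentre (the quaternary C–Me carbon) is taken as one enantiomer by crystallising a cinchona alkaloid salt, and it relays the other four.

Locants for tricyclic compounds follow tricyclo[5.3.1.0(1,5)]undecane: C1 and C7 are the bridgeheads, C11 is the one-carbon carbonyl bridge, C8–C10 the three-carbon bridge, C5–C6 the ethano bridge, and C1–C5 the cyclopentane.

Assumption 1: 2-methylphloroglucinol, isobutyryl chloride, 1-bromobut-2-yne, prenyl bromide, prenyl acetate, cinchonine and cinchonidine are catalogue chemicals.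

Assumption 2: 8 is defined as whichever pseudo-enantiomeric base, cinchonine or cinchonidine, gives the salt of the (6S) acid as the less soluble diastereomer.

## Route

Step 1
Reactants: 1 2-methylbenzene-1,3,5-triol (2-methylphloroglucinol); 2 2-methylpropanoyl chloride (isobutyryl chloride)
Product: 3 1-(2,4,6-trihydroxy-3-methylphenyl)-2-methylpropan-1-one
Conditions: AlCl3 (3.5 equiv), PhNO2/CH2Cl2, 0 °C to 60 °C; aq HCl
Reagents that add atoms: isobutyryl chloride (2) CC(C)C(Cl)=O
Why: Friedel–Crafts C-acylation of the strongly activated triol at one of its two equivalent free positions; the acyl group deactivates the ring against a second acylation and no stereocentre is formed.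

Step 2
Reactants: 3 1-(2,4,6-trihydroxy-3-methylphenyl)-2-methylpropan-1-one; 4 1-bromobut-2-yne
Product: 5 1-[3-(but-2-yn-1-yl)-2,4,6-trihydroxy-5-methylphenyl]-2-methylpropan-1-one
Conditions: 4 (1.0 equiv), 10% aq KOH, 0 °C; then 1 M HCl
Reagents that add atoms: 1-bromobut-2-yne (4) CC#CCBr
Why: SN2 C-alkylation of the phloroglucinol polyanion in water at its only unsubstituted ring carbon (the classical aqueous-alkali C-alkylation of acylphloroglucinols), driven by rearomatisation; no stereocentre is formed.

Step 3
Reactants: 5 1-[3-(but-2-yn-1-yl)-2,4,6-trihydroxy-5-methylphenyl]-2-methylpropan-1-one; 6 1-bromo-3-methylbut-2-ene (prenyl bromide)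
Product: 7 rac-4-(but-2-yn-1-yl)-3,5-dihydroxy-6-methyl-6-(3-methylbut-2-en-1-yl)-2-(2-methylpropanoyl)cyclohexa-2,4-dien-1-one
Conditions: NaOMe (3 equiv), MeOH, 6 (1.2 equiv), 0 °C to rt; then 1 M HCl
Reagents that add atoms: prenyl bromide (6) CC(C)=CCBr
Why: Dearomative C-alkylation of the trianion (the reaction type used to make hop β-acids) is expected to favour the less hindered methyl-bearing carbon over the butynyl-bearing one; the quaternary C6 is formed as a racemate and the minor regioisomer is removed by chromatography.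

Step 4
Reactants: 7 rac-4-(but-2-yn-1-yl)-3,5-dihydroxy-6-methyl-6-(3-methylbut-2-en-1-yl)-2-(2-methylpropanoyl)cyclohexa-2,4-dien-1-one; 8 cinchonine or cinchonidine
Product: 10 (6S)-4-(but-2-yn-1-yl)-3,5-dihydroxy-6-methyl-6-(3-methylbut-2-en-1-yl)-2-(2-methylpropanoyl)cyclohexa-2,4-dien-1-one, via cinchona salt 9 (not isolated)
Conditions: 8 (0.5 equiv, pseudo-enantiomer chosen to crystallise the 6S acid), EtOAc/heptane, 60 °C to 5 °C, one recrystallisation; moist crystals shaken with 1 M HCl/EtOAc
Reagents that add atoms: none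
Why: Classical resolution by diastereomeric salt crystallisation: the dienolic trione is a vinylogous acid (pKa about 5) of the hop-acid type, which gives crystalline cinchona salts; no stereocentre is made, the (6S) enantiomer is selected, and this quaternary centre dictates every later stereocentre.

Step 5
Reactants: 10 (6S)-4-(but-2-yn-1-yl)-3,5-dihydroxy-6-methyl-6-(3-methylbut-2-en-1-yl)-2-(2-methylpropanoyl)cyclohexa-2,4-dien-1-one
Product: 13 (1S,3R,5R,7S)-3-acetyl-10-hydroxy-4,4,7-trimethyl-9-(2-methylpropanoyl)tricyclo[5.3.1.0(1,5)]undec-9-ene-8,11-dione, via tertiary carbocation 11 (not isolated), via exocyclic enol 12 (not isolated)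
Conditions: graphite-felt anode, Pt cathode, undivided cell, constant current, 2.2 F/mol, (4-BrC6H4)3N (10 mol%), 2,6-lutidine (0.3 equiv), nBu4NBF4, HFIP/CH2Cl2/H2O 10:5:1, 0 °C
Reagents that add atoms: water O
Why: Proposed new method: anodic radical–polar crossover bicyclisation – one-electron oxidation of the dienolate (directly or by the aminium mediator) gives the stabilised trione radical at the butynyl-bearing carbon, which closes 5-exo-trig onto the prenyl group on the neighbouring quaternary carbon, so the new C1–C5 bond can only form on the face carrying that prenyl group (C1 is thus fixed by C7, and of the two C5 epimers only the one with the side chain exo, syn to the C11 bridge, can close the third ring); the tertiary radical is oxidised a second time to cation 11, which is captured 5-exo-dig by the but-2-ynyl group in ionising HFIP to make C3–C4, and the linear vinyl cation is hydrated to enol 12, which is protonated at C3 from the open face remote from the C11 carbonyl bridge, leaving the acetyl group syn to that bridge (3R); the closest known chemistry is the Mn(OAc)3/Cu(OAc)2 oxidative radical cyclisation of dearomatised diprenyl acylphloroglucinols, anodic oxidative cyclisation of 1,3-dicarbonyl enolates, and methylacetylene-terminated cationic polyene cyclisations that deliver methyl ketones.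

Step 6
Reactants: 13 (1S,3R,5R,7S)-3-acetyl-10-hydroxy-4,4,7-trimethyl-9-(2-methylpropanoyl)tricyclo[5.3.1.0(1,5)]undec-9-ene-8,11-dione; 14 3-methylbut-2-en-1-yl acetate (prenyl acetate)
Product: 15 (1R,3R,5R,7S,9S)-3-acetyl-4,4,7-trimethyl-9-(3-methylbut-2-en-1-yl)-9-(2-methylpropanoyl)tricyclo[5.3.1.0(1,5)]undecane-8,10,11-trione
Conditions: Pd(PPh3)4 (5 mol%), 14 (1.5 equiv), THF, 40 °C
Reagents that add atoms: prenyl acetate (14) CC(C)=CCOC(C)=O
Why: Tsuji–Trost allylation under base-free conditions (the released acetate deprotonates the acidic triketone, so C3 is not epimerised): O-prenyl enol ethers re-ionise under zerovalent palladium until the carbon nucleophile is bonded to the unhindered CH2 terminus, and the electrophile approaches C9 syn to the C11 carbonyl bridge because the other face is screened by the endo hydrogens of the C5–C6 ethano bridge, which gives 9S.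

Note on descriptors: C1 is written 1S in 11–13 and 1R in 15 only because the enol changes the CIP priorities; the geometry is the same.

## Compound list

1 | 2-methylbenzene-1,3,5-triol | Cc1c(O)cc(O)cc1O | starting material
2 | 2-methylpropanoyl chloride | CC(C)C(Cl)=O | starting material
3 | 1-(2,4,6-trihydroxy-3-methylphenyl)-2-methylpropan-1-one | CC(C)C(=O)c1c(O)cc(O)c(C)c1O | intermediate
4 | 1-bromobut-2-yne | CC#CCBr | starting material
5 | 1-[3-(but-2-yn-1-yl)-2,4,6-trihydroxy-5-methylphenyl]-2-methylpropan-1-one | CC#CCc1c(O)c(C)c(O)c(C(=O)C(C)C)c1O | intermediate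
6 | 1-bromo-3-methylbut-2-ene | CC(C)=CCBr | starting material
7 | rac-4-(but-2-yn-1-yl)-3,5-dihydroxy-6-methyl-6-(3-methylbut-2-en-1-yl)-2-(2-methylpropanoyl)cyclohexa-2,4-dien-1-one (racemate) | OC1=C(CC#CC)C(O)=C(C(=O)C(C)C)C(=O)C1(C)CC=C(C)C | intermediate
8 | cinchonine or cinchonidine (structures 8 and 9 do not show the hand of the alkaloid) | C=CC1CN2CCC1CC2C(O)c1ccnc2ccccc12 | starting material
9 | cinchoninium or cinchonidinium (6S)-dienolate, the 1:1 salt of 10 and 8 | [O-]C1=C(CC#CC)C(O)=C(C(=O)C(C)C)C(=O)[C@@]1(C)CC=C(C)C.C=CC1C[NH+]2CCC1CC2C(O)c1ccnc2ccccc12 | intermediate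
10 | (6S)-4-(but-2-yn-1-yl)-3,5-dihydroxy-6-methyl-6-(3-methylbut-2-en-1-yl)-2-(2-methylpropanoyl)cyclohexa-2,4-dien-1-one | OC1=C(CC#CC)C(O)=C(C(=O)C(C)C)C(=O)[C@@]1(C)CC=C(C)C | intermediate
11 | 2-[(1S,5S,6R)-5-(but-2-yn-1-yl)-4-hydroxy-1-methyl-3-(2-methylpropanoyl)-2,8-dioxobicyclo[3.2.1]oct-3-en-6-yl]propan-2-ylium (side chain exo) | CC#CC[C@]12C(=O)[C@](C)(C[C@@H]1[C+](C)C)C(=O)C(C(=O)C(C)C)=C2O | intermediate
12 | (1S,5R,7S)-10-hydroxy-3-(1-hydroxyethylidene)-4,4,7-trimethyl-9-(2-methylpropanoyl)tricyclo[5.3.1.0(1,5)]undec-9-ene-8,11-dione (enol geometry not defined) | CC(O)=C1C[C@]23C(=O)[C@](C)(C[C@@H]2C1(C)C)C(=O)C(C(=O)C(C)C)=C3O | intermediate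
13 | (1S,3R,5R,7S)-3-acetyl-10-hydroxy-4,4,7-trimethyl-9-(2-methylpropanoyl)tricyclo[5.3.1.0(1,5)]undec-9-ene-8,11-dione (acetyl syn to the C11 bridge) | CC(=O)[C@@H]1C[C@]23C(=O)[C@](C)(C[C@@H]2C1(C)C)C(=O)C(C(=O)C(C)C)=C3O | intermediate
14 | 3-methylbut-2-en-1-yl acetate | CC(C)=CCOC(C)=O | starting material
15 | (1R,3R,5R,7S,9S)-3-acetyl-4,4,7-trimethyl-9-(3-methylbut-2-en-1-yl)-9-(2-methylpropanoyl)tricyclo[5.3.1.0(1,5)]undecane-8,10,11-trione | CC(=O)[C@@H]1C[C@]23C(=O)[C@](C)(C[C@@H]2C1(C)C)C(=O)[C@](CC=C(C)C)(C(=O)C(C)C)C3=O | target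

## Step count and risks

Total step count: 6. Longest linear sequence: 6 steps (1 to 15; the route is fully linear).

The three steps most likely to fail are steps 3, 5 and 6.

Step 3 (regioselectivity of the dearomative prenylation). The fallback sets out from 3 and comes back at 7; it blocks the free ring carbon with bromine and introduces the butynyl group last. NBS in MeCN at 0 °C brominates 3 at its only free position to give 1-(3-bromo-2,4,6-trihydroxy-5-methylphenyl)-2-methylpropan-1-one F1. Dearomative prenylation (NaOMe, MeOH, 6) then builds the quaternary centre at the methyl-bearing carbon, because the brominated carbon is deactivated, giving rac-4-bromo-3,5-dihydroxy-6-methyl-6-(3-methylbut-2-en-1-yl)-2-(2-methylpropanoyl)cyclohexa-2,4-dien-1-one F2. Zn dust in AcOH removes the bromine to leave rac-3,5-dihydroxy-6-methyl-6-(3-methylbut-2-en-1-yl)-2-(2-methylpropanoyl)cyclohexa-2,4-dien-1-one F3. Its single remaining nucleophilic ring carbon is C-alkylated with 4 (K2CO3, acetone) to give 7.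

Step 5 (the proposed anodic cascade; competing elimination, hydrogen abstraction or over-oxidation). The fallback sets out from 10 and comes back at 13; it splits the cascade into two known operations. Mn(OAc)3·2H2O (2.2 equiv) with Cu(OAc)2·H2O in AcOH at room temperature performs the established trivalent-manganese oxidative radical 5-exo cyclisation. Divalent copper intercepts the tertiary radical as the alkene, giving (1S,5S,6R)-5-(but-2-yn-1-yl)-4-hydroxy-1-methyl-3-(2-methylpropanoyl)-6-(prop-1-en-2-yl)bicyclo[3.2.1]oct-3-ene-2,8-dione F4. TfOH (0.1 equiv) in wet HFIP at 0 °C then protonates the isopropenyl group. The tertiary cation undergoes the classical methylacetylene-terminated cation–alkyne cyclisation, hydration and ketonisation to 13.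

Step 6 (O- versus C-alkylation and linear versus branched attack at a very hindered carbon). The fallback sets out from 13 and comes back at 15; it introduces the side chain as a smaller allyl group and completes it by metathesis. Allyl acetate with Pd(PPh3)4 in THF gives (1R,3R,5R,7S,9S)-3-acetyl-4,4,7-trimethyl-9-(2-methylpropanoyl)-9-(prop-2-en-1-yl)tricyclo[5.3.1.0(1,5)]undecane-8,10,11-trione F5 with the same facial preference. Cross-metathesis with excess 2-methylbut-2-ene and second-generation Grubbs catalyst in CH2Cl2 at 40 °C converts the allyl group into the prenyl group of 15.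

Further compounds
F1 | step 3 | 1-(3-bromo-2,4,6-trihydroxy-5-methylphenyl)-2-methylpropan-1-one | CC(C)C(=O)c1c(O)c(Br)c(O)c(C)c1O
F2 | step 3 | rac-4-bromo-3,5-dihydroxy-6-methyl-6-(3-methylbut-2-en-1-yl)-2-(2-methylpropanoyl)cyclohexa-2,4-dien-1-one | OC1=C(Br)C(O)=C(C(=O)C(C)C)C(=O)C1(C)CC=C(C)C
F3 | step 3 | rac-3,5-dihydroxy-6-methyl-6-(3-methylbut-2-en-1-yl)-2-(2-methylpropanoyl)cyclohexa-2,4-dien-1-one | OC1=CC(O)=C(C(=O)C(C)C)C(=O)C1(C)CC=C(C)C
F4 | step 5 | (1S,5S,6R)-5-(but-2-yn-1-yl)-4-hydroxy-1-methyl-3-(2-methylpropanoyl)-6-(prop-1-en-2-yl)bicyclo[3.2.1]oct-3-ene-2,8-dione | CC#CC[C@]12C(=O)[C@](C)(C[C@@H]1C(C)=C)C(=O)C(C(=O)C(C)C)=C2O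
F5 | step 6 | (1R,3R,5R,7S,9S)-3-acetyl-4,4,7-trimethyl-9-(2-methylpropanoyl)-9-(prop-2-en-1-yl)tricyclo[5.3.1.0(1,5)]undecane-8,10,11-trione | CC(=O)[C@@H]1C[C@]23C(=O)[C@](C)(C[C@@H]2C1(C)C)C(=O)[C@](CC=C)(C(=O)C(C)C)C3=O
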